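## Retrosynthetic overview

1. Target 15 comes from 4-O-acylation of the 3-O-acetyl-5-O-acyl shikimate 13. The 3-OAc/4-OH pattern comes from collapse of a cyclic 3,4-orthoacetate, and the 5-ester from a lipase acylation of racemic acetonide 7 that also selects the enantiomer.
2. The cyclohexene of 7 comes from the 7-oxabicyclo[2.2.1]heptene 3: hydride at C6 gives the C1 ester enolate, which expels the bridging oxygen from C2, so C1=C2 and the C5 hydroxyl appear.
3. Compound 3 comes from an endo Diels–Alder reaction of methyl furan-3-carboxylate 1 with vinylene carbonate 2. It forms C2–C3 and C4–C5 and fixes the relative configuration of C3, C4 and C5.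
4. Enabling feature: C2 and C5 are 1,4-related in the carbocycle, C5 carries oxygen, and C1 (between them, with C6) carries the ester. O5, C5, C6, C1 and C2 are therefore the five ring atoms of a 3-furoate whose oxygen is temporarily bonded to C2; C3–C4 with cis O3/O4 is the alkene of a dioxolanone.
5. Ring order: the carbocycle forms in step 1 together with the temporary oxygen bridge and carrying the dioxolanone. The bridge is opened in step 2; the dioxolanone is exchanged for a dioxolane in step 3 and removed in step 6.

Key step: step 1

Assumption: (S)-3-methylpentanoic acid (8) and (R)-2-methylbutanoic acid (14) are bought as single enantiomers. Ring atoms are numbered C1–C6 as in shikimic acid (C1 bears CO2Me; O3, O4, O5 sit on C3, C4, C5). Racemic compounds are drawn as the enantiomer that goes on to the target.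

## Route

Step 1
Reactants: 1 methyl furan-3-carboxylate; 2 vinylene carbonate (1,3-dioxol-2-one)
Product: 3 rac-methyl 5-endo,6-endo-(carbonyldioxy)-7-oxabicyclo[2.2.1]hept-2-ene-2-carboxylate (carbonate on the face away from the oxygen bridge)
Conditions: 2 (4 equiv), BHT (1 mol %), CH2Cl2, 1.3 GPa, 45 °C, 72 h; endo adduct separated from exo by chromatography
Reagents that add atoms: none
Why: Concerted suprafacial [4+2] cycloaddition (furan Diels–Alder) in which the furan ring of 1 is the diene (its oxygen and four carbons become O5, C2, C1, C6 and C5) and the C=C of 2 is the dienophile (C3 and C4 with O3 and O4), so C2–C3 and C4–C5 form together; the closest known reactions are the cycloaddition of furan itself with vinylene carbonate and those of 3-furoic acid derivatives with maleimides. The carbocycle closes as the six-membered ring of a 7-oxabicyclo[2.2.1]heptene in one pericyclic event, and the ester stays conjugated to the remaining C1=C6 alkene, which offsets the loss of furan aromaticity. C3 and C4 should come out cis because the dienophile is a (Z)-alkene locked in a five-membered ring and adds suprafacially, C2 and C5 are cis through the oxygen bridge, and the endo (Alder) transition state places the carbonate anti to the bridge, which is the C3/C4-cis, C4/C5-trans pattern of the target. The selectivity needed is endo over exo, and kinetic control should secure it: pressure favours the more compact endo transition state and the low temperature suppresses the cycloreversion that would feed the exo adduct. There is no regiochemical question because 2 is symmetric, and the product is racemic; the absolute configuration is fixed in step 5.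

Step 2
Reactants: 3
Product: 5 rac-methyl 3,4-O-carbonylshikimate (cyclic carbonate on the cis-3,4-diol; 5-OH free), via lithium ester enolate 4 (not isolated)
Conditions: LiBH(s-Bu)3 (1.05 equiv), THF, −78 → 0 °C; then AcOH (1.2 equiv)
Reagents that add atoms: none
Why: Conjugate hydride addition to the strained enoate (hydride to C6) gives enolate 4, which expels the bridging oxygen from the adjacent bridgehead C2 by E1cB elimination (the enolate-triggered opening known for 7-oxanorbornane-2-carboxylates and the hydride addition–elimination known for 7-oxanorbornenyl sulfones), so C1=C2 and the C5 hydroxyl appear while C3, C4 and C5 stay untouched; a shift of the carbonate to O4/O5 by the C5 alkoxide would be harmless because step 3 removes the carbonate.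

Step 3
Reactants: 5
Product: 7 rac-methyl 3,4-O-isopropylideneshikimate, via rac-methyl shikimate 6 (not isolated)
Conditions: K2CO3 (0.2 equiv), MeOH, 0 °C; TsOH·H2O (0.5 equiv), evaporate; Me2C(OMe)2, acetone, rt; Et3N quench
Reagents that add atoms: 2,2-dimethoxypropane, COC(C)(C)OC
Why: Base-catalysed transesterification turns the cyclic carbonate into dimethyl carbonate and triol 6, and acid-catalysed transketalisation then engages only the cis-3,4-diol (cis-fused dioxolane, the standard acetonide of methyl shikimate), leaving the trans-disposed 5-OH free.

Step 4
Reactants: 8 (S)-3-methylpentanoic acid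
Product: 9 vinyl (S)-3-methylpentanoate
Conditions: vinyl acetate (20 equiv, as solvent), Pd(OAc)2 (2 mol %), KOH (10 mol %), rt, 24 h
Reagents that add atoms: vinyl acetate, C=COC(C)=O
Why: Palladium diacetate-catalysed transvinylation (vinyl interchange between a carboxylic acid and vinyl acetate) gives the enol ester needed as an irreversible acyl donor; the stereocentre is β to the carboxyl and is not touched.

Step 5
Reactants: 7 rac-methyl 3,4-O-isopropylideneshikimate; 9 vinyl (S)-3-methylpentanoate
Product: 10 methyl (3R,4S,5R)-3,4-O-isopropylidene-5-O-[(S)-3-methylpentanoyl]shikimate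
Conditions: Novozym 435 (Candida antarctica lipase B on acrylic resin), 9 (3 equiv), t-BuOMe, 4 Å molecular sieves, 40 °C, stopped at no more than half conversion; chromatography
Reagents that add atoms: none
Why: Lipase-catalysed irreversible transesterification with an enol ester, run as a kinetic resolution of a secondary alcohol: by Kazlauskas' rule the (5R)-carbinol (larger flank the dioxolane-bearing C4, smaller flank C6H2) is the fast enantiomer, so the enantiomer of 7 with the target's C3, C4 and C5 configuration should leave as ester 10 carrying the acyl group the target needs, while the (3S,4R,5S)-alcohol stays behind and is removed.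

Step 6
Reactants: 10
Product: 11 methyl (3R,4R,5R)-3,4-dihydroxy-5-[(S)-3-methylpentanoyl]oxycyclohex-1-ene-1-carboxylate
Conditions: AcOH–H2O (4:1), 45 °C
Reagents that add atoms: none
Why: Mild acid hydrolysis of the isopropylidene acetal frees the cis-3,4-diol; the three ester groups and all stereocentres should survive, and acyl migration from O5 is slow under acidic conditions.

Step 7
Reactants: 11
Product: 13 methyl (3R,4S,5R)-3-acetoxy-4-hydroxy-5-[(S)-3-methylpentanoyl]oxycyclohex-1-ene-1-carboxylate, via cyclic methyl orthoacetate 12 (not isolated)
Conditions: MeC(OMe)3 (3 equiv), CSA (5 mol %), CH2Cl2, rt; then AcOH–H2O (4:1), rt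
Reagents that add atoms: trimethyl orthoacetate, CC(OC)(OC)OC; water, O
Why: Acid-catalysed exchange gives the cis-fused 2-methoxy-2-methyl-1,3-dioxolane 12, and aqueous acid collapses its hemiorthoester with the usual stereoelectronic preference for the axial ester (orthoester route to monoesters of cis-diols), which in the shikimate half-chair with O4 and O5 equatorial is the acetate on the pseudoaxial allylic O3, leaving the equatorial 4-OH free.

Step 8
Reactants: 13; 14 (R)-2-methylbutanoic acid
Product: 15 methyl (3R,4S,5R)-3-acetoxy-4-[(2R)-2-methylbutanoyl]oxy-5-[(3S)-3-methylpentanoyl]oxycyclohex-1-ene-1-carboxylate (CNP0188172.1)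
Conditions: 14 (1.5 equiv), DCC (1.5 equiv), DMAP (0.1 equiv), CH2Cl2, 0 °C → rt
Reagents that add atoms: none
Why: Steglich esterification (carbodiimide activation, DMAP acyl transfer) of the remaining equatorial 4-OH; the low temperature and catalytic DMAP are chosen to keep the 3-acetate from migrating to O4 and the α-stereocentre of 14 from epimerising through a ketene.

## Compound list

1 | methyl furan-3-carboxylate | COC(=O)c1ccoc1 | starting material
2 | vinylene carbonate (1,3-dioxol-2-one) | O=C1OC=CO1 | starting material
3 | rac-methyl 5-endo,6-endo-(carbonyldioxy)-7-oxabicyclo[2.2.1]hept-2-ene-2-carboxylate | COC(=O)C1=C[C@H]2O[C@@H]1[C@H]3OC(=O)O[C@@H]23 | intermediate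
4 | lithium ester enolate of the C6-reduced adduct (racemic) | COC(O[Li])=C1C[C@H]2O[C@@H]1[C@H]3OC(=O)O[C@@H]23 | intermediate (not isolated)
5 | rac-methyl 3,4-O-carbonylshikimate | O[C@@H]1CC(C(=O)OC)=C[C@H]2OC(=O)O[C@@H]12 | intermediate
6 | rac-methyl shikimate | O[C@@H]1CC(C(=O)OC)=C[C@@H](O)[C@H]1O | intermediate (not isolated)
7 | rac-methyl 3,4-O-isopropylideneshikimate | O[C@@H]1CC(C(=O)OC)=C[C@H]2OC(C)(C)O[C@@H]12 | intermediate
8 | (S)-3-methylpentanoic acid | CC[C@H](C)CC(=O)O | starting material
9 | vinyl (S)-3-methylpentanoate | CC[C@H](C)CC(=O)OC=C | intermediate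
10 | methyl (3R,4S,5R)-3,4-O-isopropylidene-5-O-[(S)-3-methylpentanoyl]shikimate | CC[C@H](C)CC(=O)O[C@@H]1CC(C(=O)OC)=C[C@H]2OC(C)(C)O[C@@H]12 | intermediate
11 | methyl (3R,4R,5R)-3,4-dihydroxy-5-[(S)-3-methylpentanoyl]oxycyclohex-1-ene-1-carboxylate | CC[C@H](C)CC(=O)O[C@@H]1CC(C(=O)OC)=C[C@@H](O)[C@H]1O | intermediate
12 | cyclic methyl orthoacetate of 11 on O3/O4 (both epimers at the orthoester carbon) | CC[C@H](C)CC(=O)O[C@@H]1CC(C(=O)OC)=C[C@H]2OC(C)(OC)O[C@@H]12 | intermediate (not isolated)
13 | methyl (3R,4S,5R)-3-acetoxy-4-hydroxy-5-[(S)-3-methylpentanoyl]oxycyclohex-1-ene-1-carboxylate | CC[C@H](C)CC(=O)O[C@@H]1CC(C(=O)OC)=C[C@@H](OC(C)=O)[C@H]1O | intermediate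
14 | (R)-2-methylbutanoic acid | CC[C@@H](C)C(=O)O | starting material
15 | methyl (3R,4S,5R)-3-acetoxy-4-[(2R)-2-methylbutanoyl]oxy-5-[(3S)-3-methylpentanoyl]oxycyclohex-1-ene-1-carboxylate | CC[C@H](C)CC(=O)O[C@@H]1CC(C(=O)OC)=C[C@@H](OC(C)=O)[C@H]1OC(=O)[C@H](C)CC | target

## Step count

Total steps: 8. Longest linear sequence: 7 (steps 1, 2, 3, 5, 6, 7, 8); step 4 is a one-step side branch.

## Steps most likely to fail

**Step 1.** The cycloaddition may stall at low conversion because both partners are weakly activated, and the endo preference may be poor or eroded by cycloreversion and re-addition. Fallback: accept the exo topology and correct C5 afterwards. It sets out from 1 and 2 and comes back to the route at 7.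
- Heating 1 in neat 2 (120 °C, sealed tube, BHT) should accumulate the exo adduct, rac-methyl 5-exo,6-exo-(carbonyldioxy)-7-oxabicyclo[2.2.1]hept-2-ene-2-carboxylate F1.
- Opening with LiBH(s-Bu)3 as in step 2, through the corresponding lithium ester enolate F2, should give the all-cis alcohol rac-methyl 3,4-O-carbonyl-5-epi-shikimate F3.
- Mitsunobu esterification (4-nitrobenzoic acid, PPh3, DIAD, THF, 0 °C) should invert C5 by SN2 attack on the face away from the carbonate and give rac-methyl 3,4-O-carbonyl-5-O-(4-nitrobenzoyl)shikimate F4.
- K2CO3/MeOH then removes the carbonate and the nitrobenzoate together to give 6, which is carried into the acetonide formation of step 3 to reach 7.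

**Step 2.** The hydride may attack the cyclic carbonate or the ester carbonyl, the enolate may be protonated before it eliminates, or the new enoate may be reduced a second time. Fallback: separate the reduction from the elimination. It sets out from 3 and comes back at 5.
- Hydrogenation (H2, 1 atm, Pd/C, EtOAc), with delivery from the face of the oxygen bridge, should give the saturated ester rac-methyl 5-endo,6-endo-(carbonyldioxy)-7-oxabicyclo[2.2.1]heptane-2-endo-carboxylate F5.
- LiN(SiMe3)2 (THF, −78 → 0 °C, then AcOH) deprotonates C1 to the same enolate 4, which opens to 5.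

**Step 5.** The enzyme may discriminate poorly between the enantiomers of 7 or transfer the β-branched acyl group too slowly, so that 10 is contaminated by its diastereomer from the antipodal core. Fallback: physical resolution followed by chemical acylation. It sets out from 7 and comes back at 10.
- The enantiomers of 7 are separated by preparative chromatography on a chiral stationary phase (amylose tris(3,5-dimethylphenylcarbamate), supercritical CO2/MeOH).
- The (3R,4S,5R)-enantiomer of 7 is esterified with acid 8 (DCC, DMAP, CH2Cl2, 0 °C → rt) to give 10. This makes no compound outside the list (F0).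
- If the lipase turns out to prefer the other enantiomer, the recovered alcohol is the wanted one and is esterified in the same way.

## Further compounds

F1 | step 1 | rac-methyl 5-exo,6-exo-(carbonyldioxy)-7-oxabicyclo[2.2.1]hept-2-ene-2-carboxylate | COC(=O)C1=C[C@@H]2O[C@H]1[C@H]3OC(=O)O[C@@H]23
F2 | step 1 | lithium ester enolate of the C6-reduced exo adduct (racemic, not isolated) | COC(O[Li])=C1C[C@@H]2O[C@H]1[C@H]3OC(=O)O[C@@H]23
F3 | step 1 | rac-methyl 3,4-O-carbonyl-5-epi-shikimate | O[C@H]1CC(C(=O)OC)=C[C@H]2OC(=O)O[C@@H]12
F4 | step 1 | rac-methyl 3,4-O-carbonyl-5-O-(4-nitrobenzoyl)shikimate | O=C(O[C@@H]1CC(C(=O)OC)=C[C@H]2OC(=O)O[C@@H]12)c1ccc(cc1)[N+](=O)[O-]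
F5 | step 2 | rac-methyl 5-endo,6-endo-(carbonyldioxy)-7-oxabicyclo[2.2.1]heptane-2-endo-carboxylate | COC(=O)[C@@H]1C[C@H]2O[C@@H]1[C@H]3OC(=O)O[C@@H]23
F0 | step 5 | none | none
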